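**Plan**

1. Ring B is numbered C1 (enone arm), C2 (OMe), C3 (OH), C4 (OH), C5 (1,1-dimethylallyl), C6 (H); ring A is the 4-hydroxybenzoyl ring. The enabling feature is that C1–C4 of ring B are four contiguous carbons that can each carry oxygen (a squarate pattern), while C5–C6 map onto an alkyne that already holds the quaternary carbon.
2. Retrosynthetic cuts, in order: the C3 O–methyl and ring A O–isopropyl bonds; the C1–vinyl bond of the enone arm (C1 oxygen as triflate); the C4–C5 bond of ring B (ring expansion); the C1–C6 bond (acetylide addition to dimethyl squarate); the C5–C6 bond (one-carbon homologation of 2,2-dimethylbut-3-enal).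
3. Forward: 2,2-dimethylbut-3-enoic acid is taken to the alcohol, the aldehyde, the 1,1-dibromoalkene and the lithium acetylide, which adds to dimethyl squarate; one thermal step then expands the four-membered ring to the ring B benzoquinone.
4. Reduction to the hydroquinone, triflation of the unhindered C1 hydroxyl, Heck coupling with the ring A vinyl ketone (two steps from 4'-hydroxyacetophenone) and a final BCl3 step that frees the C3 and ring A hydroxyls complete the route.
5. Stereochemistry: the target has no stereocentre. The E enone comes from syn insertion and syn β-hydride elimination in the Heck step. The racemic carbinol carbon of the cyclobutenone becomes sp2 in the key step.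

Key step: step 5

Remark on the chemistry: 2,2-dimethylbut-3-enal is volatile, so it is assumed to be carried from step 2 into step 3 as a dried CH2Cl2 solution without concentration.

**Route**

Step 1
Reactants: 1 2,2-dimethylbut-3-enoic acid
Product: 2 2,2-dimethylbut-3-en-1-ol
Conditions: LiAlH4, Et2O, 0 °C to rt; then H2O, aq. NaOH
Reagents that add atoms: none
Why: LiAlH4 reduction of a carboxylic acid should give the primary alcohol and leave the isolated terminal alkene untouched.

Step 2
Reactants: 2 2,2-dimethylbut-3-en-1-ol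
Product: 3 2,2-dimethylbut-3-enal
Conditions: Dess–Martin periodinane, CH2Cl2, 0 °C to rt; aq. NaHCO3 wash, dried solution used directly
Reagents that add atoms: none
Why: Dess–Martin oxidation of a primary alcohol stops at the aldehyde, which has no α-hydrogen and so can neither enolise nor move its double bond into conjugation.

Step 3
Reactants: 3 2,2-dimethylbut-3-enal
Product: 4 1,1-dibromo-3,3-dimethylpenta-1,4-diene
Conditions: CBr4, PPh3, CH2Cl2, 0 °C
Reagents that add atoms: carbon tetrabromide, BrC(Br)(Br)Br
Why: The first stage of the Corey–Fuchs homologation (Wittig reaction of the dibromomethylene ylide formed in the flask) is known for α-quaternary aldehydes and turns a volatile aldehyde into a non-volatile alkyne precursor.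

Step 4
Reactants: 4 1,1-dibromo-3,3-dimethylpenta-1,4-diene; 5 dimethyl squarate (3,4-dimethoxycyclobut-3-ene-1,2-dione)
Product: 7 rac-4-hydroxy-2,3-dimethoxy-4-(3,3-dimethylpent-4-en-1-yn-1-yl)cyclobut-2-en-1-one, via lithium acetylide 6 (not isolated)
Conditions: n-BuLi (2.0 equiv), THF, −78 °C to rt; recooled to −78 °C and cannulated into 5, THF, −78 °C; aq. NH4Cl
Reagents that add atoms: none
Why: The second Corey–Fuchs stage (bromine–lithium exchange, Fritsch–Buttenberg–Wiechell-type 1,2-hydrogen shift, deprotonation) should give the lithium acetylide without isolation of the volatile enyne, and 1,2-addition of a lithium acetylide to one carbonyl of dimethyl squarate at −78 °C is the standard entry to 4-alkynyl-4-hydroxycyclobutenones; the new carbinol centre is racemic and is not carried further.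

Step 5
Reactants: 7 rac-4-hydroxy-2,3-dimethoxy-4-(3,3-dimethylpent-4-en-1-yn-1-yl)cyclobut-2-en-1-one
Product: 10 2,3-dimethoxy-5-(2-methylbut-3-en-2-yl)cyclohexa-2,5-diene-1,4-dione, via enynyl ketene 8 (not isolated), via aryl-phenoxyl diradical 9 (not isolated)
Conditions: p-xylene (0.01 M, degassed), 138 °C, argon
Reagents that add atoms: none
Why: On heating, the acyl–carbinol σ bond of the four-membered ring should break in a conrotatory 4π electrocyclic opening whose torquoselectivity turns the hydroxyl outward and the alkynyl group toward the new ketene, giving the (Z)-enynyl ketene 8. The ketene carbon then bonds to the distal alkyne carbon, which forms the C4–C5 bond and closes ring B in a six-membered 6-endo-dig (Myers–Saito-like) mode to diradical 9, and transfer of the hydroxyl hydrogen to the ring radical centre at C6 gives quinone 10. This is the Moore rearrangement, known for 4-alkynyl-4-hydroxy-2,3-dialkoxycyclobutenones that carry alkyl groups on the alkyne. No stereocentre is formed and the carbinol centre of 7 is lost. The step needs six-membered over five-membered (5-exo-dig) closure, which would lead to an alkylidenecyclopentenedione; the tertiary alkyl group gives no stabilisation to the exocyclic vinyl radical of the five-membered path, and the attacking ketene carbon carries only its collinear oxygen, so the quaternary carbon should meet little steric resistance at the alkyne terminus. High dilution and exclusion of air should keep the diradical from intermolecular hydrogen abstraction and from addition to the pendant vinyl group.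

Step 6
Reactants: 10 2,3-dimethoxy-5-(2-methylbut-3-en-2-yl)cyclohexa-2,5-diene-1,4-dione
Product: 11 2,3-dimethoxy-5-(2-methylbut-3-en-2-yl)benzene-1,4-diol
Conditions: Na2S2O4, EtOAc/H2O, rt, argon
Reagents that add atoms: none
Why: Dithionite reduction of a benzoquinone to its hydroquinone is fast in a two-phase system and should not touch the isolated alkene.

Step 7
Reactants: 11 2,3-dimethoxy-5-(2-methylbut-3-en-2-yl)benzene-1,4-diol
Product: 12 4-hydroxy-2,3-dimethoxy-5-(2-methylbut-3-en-2-yl)phenyl trifluoromethanesulfonate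
Conditions: PhNTf2 (1.05 equiv), Et3N, CH2Cl2 (degassed), 0 °C to rt
Reagents that add atoms: N-phenylbis(trifluoromethanesulfonimide), O=S(=O)(N(c1ccccc1)S(=O)(=O)C(F)(F)F)C(F)(F)F
Why: Phenol triflation with the bulky, mild reagent PhNTf2 should take place at the C1 hydroxyl, which is more acidic and far less hindered than the C4 hydroxyl wedged between the C3 methoxyl and the quaternary carbon, the same bias that governs mono-functionalisation of 2-tert-butylhydroquinone.

Step 8
Reactants: 13 4'-hydroxyacetophenone
Product: 14 1-[4-(propan-2-yloxy)phenyl]ethan-1-one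
Conditions: 2-bromopropane, K2CO3, DMF, 60 °C
Reagents that add atoms: 2-bromopropane, CC(C)Br
Why: Williamson ether synthesis on an acidic para-acylphenol is routine, and the isopropyl ether is chosen because BCl3 removes it in the last step.

Step 9
Reactants: 14 1-[4-(propan-2-yloxy)phenyl]ethan-1-one
Product: 16 1-[4-(propan-2-yloxy)phenyl]prop-2-en-1-one, via Mannich base 15 (not isolated)
Conditions: (CH2O)n, diisopropylammonium trifluoroacetate (1 equiv), CF3CO2H (0.1 equiv), THF, reflux; product stored cold and used promptly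
Reagents that add atoms: paraformaldehyde (formaldehyde), C=O
Why: Mannich condensation of the aryl methyl ketone with the iminium ion formed in the flask, followed by elimination of the secondary amine from Mannich base 15, is an established one-flask α-methylenation that gives aryl vinyl ketones.

Step 10
Reactants: 12 4-hydroxy-2,3-dimethoxy-5-(2-methylbut-3-en-2-yl)phenyl trifluoromethanesulfonate; 16 1-[4-(propan-2-yloxy)phenyl]prop-2-en-1-one
Product: 17 (E)-3-[4-hydroxy-2,3-dimethoxy-5-(2-methylbut-3-en-2-yl)phenyl]-1-[4-(propan-2-yloxy)phenyl]prop-2-en-1-one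
Conditions: Pd(OAc)2 (5 mol %), 1,3-bis(diphenylphosphino)propane (6 mol %), Cy2NMe, 16 (2 equiv, in portions), DMF, 90 °C
Reagents that add atoms: none
Why: The Mizoroki–Heck reaction of an aryl triflate with an electron-poor terminal alkene under chelating-bisphosphine conditions should arylate the β-carbon, syn insertion and syn β-hydride elimination giving the E enone; the vinyl group on C5 is unactivated, hindered and unable to isomerise because it sits on a quaternary carbon.

Step 11
Reactants: 17 (E)-3-[4-hydroxy-2,3-dimethoxy-5-(2-methylbut-3-en-2-yl)phenyl]-1-[4-(propan-2-yloxy)phenyl]prop-2-en-1-one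
Product: 19 (E)-3-[3,4-dihydroxy-2-methoxy-5-(2-methylbut-3-en-2-yl)phenyl]-1-(4-hydroxyphenyl)prop-2-en-1-one, via cyclic chloroborate 18 (not isolated)
Conditions: BCl3 (5 equiv), CH2Cl2, −78 °C to 0 °C; then H2O
Reagents that add atoms: none
Why: In this Lewis-acid ether cleavage the C4 hydroxyl should become an aryloxydichloroborane that chelates the neighbouring C3 methoxyl and delivers chloride to its methyl group, closing the dioxaborole of 18, while BCl3 cleaves isopropyl aryl ethers much faster than unassisted methyl ethers, so the C2 methoxyl, which the ring-bound boron cannot reach, should remain.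

**Compound list**

1 | 2,2-dimethylbut-3-enoic acid | C=CC(C)(C)C(=O)O | starting material
2 | 2,2-dimethylbut-3-en-1-ol | C=CC(C)(C)CO | intermediate
3 | 2,2-dimethylbut-3-enal | C=CC(C)(C)C=O | intermediate
4 | 1,1-dibromo-3,3-dimethylpenta-1,4-diene | C=CC(C)(C)C=C(Br)Br | intermediate
5 | dimethyl squarate (3,4-dimethoxycyclobut-3-ene-1,2-dione) | COC1=C(OC)C(=O)C1=O | starting material
6 | lithium 3,3-dimethylpent-4-en-1-yn-1-ide (not isolated) | [Li]C#CC(C)(C)C=C | intermediate
7 | rac-4-hydroxy-2,3-dimethoxy-4-(3,3-dimethylpent-4-en-1-yn-1-yl)cyclobut-2-en-1-one | COC1=C(OC)C(O)(C#CC(C)(C)C=C)C1=O | intermediate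
8 | (3Z)-4-hydroxy-2,3-dimethoxy-7,7-dimethylnona-1,3,8-trien-5-yn-1-one, the enynyl ketene (not isolated) | O=C=C(OC)/C(OC)=C(/O)C#CC(C)(C)C=C | intermediate
9 | 2-hydroxy-3,4-dimethoxy-6-(2-methylbut-3-en-2-yl)-5-oxylphenyl diradical (not isolated) | [O]c1c(OC)c(OC)c(O)[c]c1C(C)(C)C=C | intermediate
10 | 2,3-dimethoxy-5-(2-methylbut-3-en-2-yl)cyclohexa-2,5-diene-1,4-dione | COC1=C(OC)C(=O)C(C(C)(C)C=C)=CC1=O | intermediate
11 | 2,3-dimethoxy-5-(2-methylbut-3-en-2-yl)benzene-1,4-diol | COc1c(O)cc(C(C)(C)C=C)c(O)c1OC | intermediate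
12 | 4-hydroxy-2,3-dimethoxy-5-(2-methylbut-3-en-2-yl)phenyl trifluoromethanesulfonate | COc1c(OS(=O)(=O)C(F)(F)F)cc(C(C)(C)C=C)c(O)c1OC | intermediate
13 | 4'-hydroxyacetophenone | CC(=O)c1ccc(O)cc1 | starting material
14 | 1-[4-(propan-2-yloxy)phenyl]ethan-1-one | CC(=O)c1ccc(OC(C)C)cc1 | intermediate
15 | 3-[di(propan-2-yl)amino]-1-[4-(propan-2-yloxy)phenyl]propan-1-one, the Mannich base (not isolated) | CC(C)Oc1ccc(C(=O)CCN(C(C)C)C(C)C)cc1 | intermediate
16 | 1-[4-(propan-2-yloxy)phenyl]prop-2-en-1-one | C=CC(=O)c1ccc(OC(C)C)cc1 | intermediate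
17 | (E)-3-[4-hydroxy-2,3-dimethoxy-5-(2-methylbut-3-en-2-yl)phenyl]-1-[4-(propan-2-yloxy)phenyl]prop-2-en-1-one | C=CC(C)(C)c1cc(/C=C/C(=O)c2ccc(OC(C)C)cc2)c(OC)c(OC)c1O | intermediate
18 | (E)-3-[2-chloro-4-methoxy-7-(2-methylbut-3-en-2-yl)-1,3,2-benzodioxaborol-5-yl]-1-[4-(dichloroboranyloxy)phenyl]prop-2-en-1-one, the cyclic chloroborate (not isolated) | C=CC(C)(C)c1cc(/C=C/C(=O)c2ccc(OB(Cl)Cl)cc2)c(OC)c2OB(Cl)Oc12 | intermediate
19 | (E)-3-[3,4-dihydroxy-2-methoxy-5-(2-methylbut-3-en-2-yl)phenyl]-1-(4-hydroxyphenyl)prop-2-en-1-one | C=CC(C)(C)c1cc(/C=C/C(=O)c2ccc(O)cc2)c(OC)c(O)c1O | target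

**Step count**

Total: 11 steps. Longest linear sequence: 9 steps (steps 1–7, 10 and 11, from acid 1); steps 8 and 9 form the two-step side branch to vinyl ketone 16.

**Steps most likely to fail**

Step 5. The enynyl ketene may close at the proximal alkyne carbon (five-membered mode), or the diradical may be intercepted by solvent or by the pendant vinyl group before it takes up the hydroxyl hydrogen. The fallback closes ring B by a pericyclic 6π electrocyclisation, which has no five-membered alternative. It sets out from aldehyde 3 and comes back to the route at hydroquinone 11, so steps 3 to 6 are bypassed. Takai iodo-olefination of 3 (CHI3, CrCl2, THF, 0 °C) should give (E)-1-iodo-3,3-dimethylpenta-1,4-diene F1. Iodine–lithium exchange (t-BuLi, 2 equiv, Et2O, −78 °C) gives [(E)-3,3-dimethylpenta-1,4-dien-1-yl]lithium F2, which is added to dimethyl squarate 5 (THF, −78 °C; aq. NH4Cl) to give rac-4-[(E)-3,3-dimethylpenta-1,4-dien-1-yl]-4-hydroxy-2,3-dimethoxycyclobut-2-en-1-one F3. Heating F3 in degassed toluene under argon should open it to the dienyl ketene (3Z,5E)-4-hydroxy-2,3-dimethoxy-7,7-dimethylnona-1,3,5,8-tetraen-1-one F4, which closes to rac-4-hydroxy-2,3-dimethoxy-6-(2-methylbut-3-en-2-yl)cyclohexa-2,4-dien-1-one F5 and tautomerises to 11.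

Step 10. Under the hot basic conditions the vinyl ketone may polymerise or take up the phenol in a conjugate addition faster than the electron-rich, para-hydroxylated triflate enters the catalytic cycle. The fallback builds the enone arm by aldol condensation, so no vinyl ketone is present and the triflate can be pushed harder. It sets out from triflate 12 and ketone 14 and comes back at chalcone 17; step 9 is then not needed. Reductive carbonylation of 12 (Pd(OAc)2, 1,3-bis(diphenylphosphino)propane, CO (1 atm), Et3SiH, Et3N, DMF, 70 °C) should give 4-hydroxy-2,3-dimethoxy-5-(2-methylbut-3-en-2-yl)benzaldehyde F6. Claisen–Schmidt condensation of F6 with 14 (excess KOH, EtOH, rt to 50 °C) should pass through the aldol adduct rac-3-hydroxy-3-[4-hydroxy-2,3-dimethoxy-5-(2-methylbut-3-en-2-yl)phenyl]-1-[4-(propan-2-yloxy)phenyl]propan-1-one F7 and, after loss of water, give 17.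

Step 11. Once the C3 oxygen is boron-bound, the twisted C2 methyl ether may also be cleaved, or the longer and warmer exposure that the methyl ether needs may cause acid-induced ring closure of the C4 oxygen onto the 1,1-dimethylallyl double bond. The fallback removes the C3 methyl group oxidatively, so that BCl3 is needed only briefly at −78 °C for the isopropyl ether. It sets out from chalcone 17 and comes back at chloroborate 18. IBX (DMF, rt) should oxidise the ortho-methoxyphenol unit, with loss of methanol, to the ortho-quinone 3-methoxy-6-(2-methylbut-3-en-2-yl)-4-{(E)-3-oxo-3-[4-(propan-2-yloxy)phenyl]prop-1-en-1-yl}cyclohexa-3,5-diene-1,2-dione F8. Na2S2O4 (EtOAc/H2O, rt) reduces F8 to the catechol (E)-3-[3,4-dihydroxy-2-methoxy-5-(2-methylbut-3-en-2-yl)phenyl]-1-[4-(propan-2-yloxy)phenyl]prop-2-en-1-one F9. BCl3 (CH2Cl2, −78 °C) then converts F9 into 18, and water gives 19 as in the route.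

**Further compounds**

F1 | step 5 | (E)-1-iodo-3,3-dimethylpenta-1,4-diene | C=CC(C)(C)/C=C/I
F2 | step 5 | [(E)-3,3-dimethylpenta-1,4-dien-1-yl]lithium | [Li]/C=C/C(C)(C)C=C
F3 | step 5 | rac-4-[(E)-3,3-dimethylpenta-1,4-dien-1-yl]-4-hydroxy-2,3-dimethoxycyclobut-2-en-1-one | COC1=C(OC)C(O)(/C=C/C(C)(C)C=C)C1=O
F4 | step 5 | (3Z,5E)-4-hydroxy-2,3-dimethoxy-7,7-dimethylnona-1,3,5,8-tetraen-1-one | O=C=C(OC)/C(OC)=C(/O)\C=C\C(C)(C)C=C
F5 | step 5 | rac-4-hydroxy-2,3-dimethoxy-6-(2-methylbut-3-en-2-yl)cyclohexa-2,4-dien-1-one | O=C1C(OC)=C(OC)C(O)=CC1C(C)(C)C=C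
F6 | step 10 | 4-hydroxy-2,3-dimethoxy-5-(2-methylbut-3-en-2-yl)benzaldehyde | C=CC(C)(C)c1cc(C=O)c(OC)c(OC)c1O
F7 | step 10 | rac-3-hydroxy-3-[4-hydroxy-2,3-dimethoxy-5-(2-methylbut-3-en-2-yl)phenyl]-1-[4-(propan-2-yloxy)phenyl]propan-1-one | C=CC(C)(C)c1cc(C(O)CC(=O)c2ccc(OC(C)C)cc2)c(OC)c(OC)c1O
F8 | step 11 | 3-methoxy-6-(2-methylbut-3-en-2-yl)-4-{(E)-3-oxo-3-[4-(propan-2-yloxy)phenyl]prop-1-en-1-yl}cyclohexa-3,5-diene-1,2-dione | C=CC(C)(C)C1=CC(/C=C/C(=O)c2ccc(OC(C)C)cc2)=C(OC)C(=O)C1=O
F9 | step 11 | (E)-3-[3,4-dihydroxy-2-methoxy-5-(2-methylbut-3-en-2-yl)phenyl]-1-[4-(propan-2-yloxy)phenyl]prop-2-en-1-one | C=CC(C)(C)c1cc(/C=C/C(=O)c2ccc(OC(C)C)cc2)c(OC)c(O)c1O
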